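**Plan**

- Retrosynthesis: open the C3 acetal (C3–O–C1) back to a butenolide lactol, cut C4=C12 (aldol/elimination) to release a C12–C15 aldehyde, remove the epoxide oxygen and the C7 methyl, cut C7–C8 of the carbocycle, then cut C4a–C5 and C10–C9 on a δ-lactone.
- Forward order: δ-lactone ring first, then the C5–C7 and C8–C10 arms, then the nine-membered ring by C7–C8 closure, then C7 methyl and epoxide, then the dihydrofuran (as a butenolide), last the pyran acetal.
- Enabling feature: C7 is a carbinol carbon bonded to the cis C8–C9 unit inside the carbocycle C4a–C5–C6–C7–C8–C9–C10–C11–C11a. A C7 aldehyde and a Z C8 alkenyl metal, both held on the trans lactone, can therefore close that ring and leave the allylic alcohol that later directs the epoxidation.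
- Stereochemistry: C11a from an oxazolidinone-controlled alkylation; C4a by anti 1,4-addition; C7 by face-selective methyl addition to the cyclononenone; C8/C9 by hydroxyl-directed epoxidation; C13/C14 from D-erythronolactone; C3 by reversible acetalisation.

Key step: step 13

Assumption: atom labels follow the target's cyclonona[c]pyran numbering (C1 ring OCH2, C3 acetal CH, C4=C12 alkene, C13 ring OCH, C14/C15 side-chain carbinols, C4a/C11a ring fusion, C7 methyl carbinol, C8/C9 epoxide, C11 bearing methylene C19) for all intermediates; alcohol 21 is drawn as its 7S epimer, but either C7 epimer serves because step 14 removes that centre.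

**Route**

Step 1
Reactants: 1 (S)-4-benzyloxazolidin-2-one; 2 3-methylbut-2-enoyl chloride
Product: 3 (S)-4-benzyl-3-(3-methylbut-2-enoyl)oxazolidin-2-one
Conditions: nBuLi, THF, −78 °C; then 2, −78 → 0 °C
Reagents that add atoms: none
Why: N-acylation of the lithiated oxazolidinone by an acid chloride is the standard entry to such imides and leaves the enoyl unit untouched.

Step 2
Reactants: 3 (S)-4-benzyl-3-(3-methylbut-2-enoyl)oxazolidin-2-one; 4 benzyl chloromethyl ether
Product: 5 (S)-4-benzyl-3-[(2R)-2-[(benzyloxy)methyl]-3-methylbut-3-enoyl]oxazolidin-2-one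
Conditions: NaN(SiMe3)2, THF, −78 °C; then 4, −78 → −30 °C
Reagents that add atoms: none
Why: γ-deprotonation gives the chelated Z(O) sodium dienolate, which is alkylated at its α-carbon on the face opposite the benzyl group (deconjugative Evans alkylation), setting C11a as R and moving the alkene into the isopropenyl group.

Step 3
Reactants: 5 (S)-4-benzyl-3-[(2R)-2-[(benzyloxy)methyl]-3-methylbut-3-enoyl]oxazolidin-2-one
Product: 6 (2S)-2-[(benzyloxy)methyl]-3-methylbut-3-en-1-ol
Conditions: LiBH4, MeOH (1 equiv), Et2O, 0 °C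
Reagents that add atoms: none
Why: reductive cleavage of the exocyclic imide carbonyl by LiBH4 gives the primary alcohol (future C4a) without touching alkene or stereocentre and returns the auxiliary.

Step 4
Reactants: 6 (2S)-2-[(benzyloxy)methyl]-3-methylbut-3-en-1-ol
Product: 7 (2R)-2-[(benzyloxy)methyl]-3-methylbut-3-enal
Conditions: Dess–Martin periodinane, NaHCO3, CH2Cl2, 0 °C
Reagents that add atoms: none
Why: buffered Dess–Martin oxidation gives the α-branched β,γ-unsaturated aldehyde without acid or base that could epimerise C11a or shift the alkene; the aldehyde should be used at once.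

Step 5
Reactants: 7 (2R)-2-[(benzyloxy)methyl]-3-methylbut-3-enal; 8 methyl 2-[bis(2,2,2-trifluoroethoxy)phosphoryl]acetate
Product: 9 methyl (2Z,4R)-4-[(benzyloxy)methyl]-5-methylhexa-2,5-dienoate
Conditions: KN(SiMe3)2, 18-crown-6, THF, −78 °C
Reagents that add atoms: none
Why: Still–Gennari olefination gives the Z enoate under kinetic control, the geometry required for lactonisation, at a temperature that spares the α-stereocentre.

Step 6
Reactants: 9 methyl (2Z,4R)-4-[(benzyloxy)methyl]-5-methylhexa-2,5-dienoate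
Product: 11 (5R)-5-(prop-1-en-2-yl)-5,6-dihydro-2H-pyran-2-one, via hydroxy Z-enoate 10 (not isolated)
Conditions: BCl3, C6HMe5, CH2Cl2, −78 °C; MeOH, → rt
Reagents that add atoms: none
Why: BCl3 with pentamethylbenzene as cation scavenger cleaves the benzyl ether at low temperature without adding to the alkenes, and the freed δ-hydroxy Z-enoate lactonises with loss of methanol.

Step 7
Reactants: 11 (5R)-5-(prop-1-en-2-yl)-5,6-dihydro-2H-pyran-2-one; 12 2-(2-bromoethyl)-1,3-dioxolane
Product: 14 (4R,5R)-4-[2-(1,3-dioxolan-2-yl)ethyl]-5-(prop-1-en-2-yl)oxan-2-one, via Grignard reagent 13 (not isolated)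
Conditions: 12, Mg, THF, rt; then CuBr·SMe2 (15 mol%), 11, THF, −78 → −40 °C; aq. NH4Cl
Reagents that add atoms: none
Why: copper-catalysed 1,4-addition of the Grignard reagent to the unsaturated δ-lactone occurs anti to the C11a substituent, as is general for 5-substituted 5,6-dihydropyran-2-ones, which sets C4a trans to C11a.

Step 8
Reactants: 14 (4R,5R)-4-[2-(1,3-dioxolan-2-yl)ethyl]-5-(prop-1-en-2-yl)oxan-2-one
Product: 15 (4R,5R)-5-(3-chloroprop-1-en-2-yl)-4-[2-(1,3-dioxolan-2-yl)ethyl]oxan-2-one
Conditions: Ca(OCl)2, CO2 (solid), CH2Cl2/H2O, 0 °C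
Reagents that add atoms: calcium hypochlorite, [Ca+2].[O-]Cl.[O-]Cl
Why: hypochlorous acid chlorinates 1,1-disubstituted alkenes by an ene-type path with allylic transposition, taking a methyl hydrogen in preference to the C11a methine hydrogen, so the 2-(chloromethyl)vinyl group forms and C11a is untouched.

Step 9
Reactants: 15 (4R,5R)-5-(3-chloroprop-1-en-2-yl)-4-[2-(1,3-dioxolan-2-yl)ethyl]oxan-2-one; 16 ethynyltrimethylsilane
Product: 17 (4R,5R)-4-[2-(1,3-dioxolan-2-yl)ethyl]-5-[5-(trimethylsilyl)pent-1-en-4-yn-2-yl]oxan-2-one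
Conditions: CuI, NaI, K2CO3, DMF, rt
Reagents that add atoms: none
Why: copper acetylide substitution of the allylic halide under carbonate base gives the skipped enyne; SN2 and SN2' attack on the 2-substituted allyl unit give the same product, and the lactone tolerates the mild base.

Step 10
Reactants: 17 (4R,5R)-4-[2-(1,3-dioxolan-2-yl)ethyl]-5-[5-(trimethylsilyl)pent-1-en-4-yn-2-yl]oxan-2-one
Product: 18 (4R,5R)-4-[2-(1,3-dioxolan-2-yl)ethyl]-5-(5-iodopent-1-en-4-yn-2-yl)oxan-2-one
Conditions: N-iodosuccinimide, AgNO3 (10 mol%), DMF, rt, dark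
Reagents that add atoms: N-iodosuccinimide, O=C1CCC(=O)N1I
Why: AgNO3-catalysed iododesilylation converts the alkynylsilane directly into the 1-iodoalkyne through a silver acetylide, with no base that could isomerise the skipped enyne.

Step 11
Reactants: 18 (4R,5R)-4-[2-(1,3-dioxolan-2-yl)ethyl]-5-(5-iodopent-1-en-4-yn-2-yl)oxan-2-one
Product: 19 (4R,5R)-4-[2-(1,3-dioxolan-2-yl)ethyl]-5-[(4Z)-5-iodopenta-1,4-dien-2-yl]oxan-2-one
Conditions: 2-nitrobenzenesulfonylhydrazide, Et3N, THF/iPrOH, rt
Reagents that add atoms: none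
Why: diimide adds H2 syn to the iodoalkyne much faster than to the 1,1-disubstituted alkene, giving the Z iodoalkene (diimide reduction); a limited charge of reagent protects the methylene group.

Step 12
Reactants: 19 (4R,5R)-4-[2-(1,3-dioxolan-2-yl)ethyl]-5-[(4Z)-5-iodopenta-1,4-dien-2-yl]oxan-2-one
Product: 20 3-[(4R,5R)-5-[(4Z)-5-iodopenta-1,4-dien-2-yl]-2-oxooxan-4-yl]propanal
Conditions: 1 M HCl, THF, rt
Reagents that add atoms: water, O
Why: dilute aqueous acid hydrolyses the dioxolane to the C7 aldehyde while lactone, skipped diene and alkenyl iodide are stable (acetal hydrolysis).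

Step 13
Reactants: 20 3-[(4R,5R)-5-[(4Z)-5-iodopenta-1,4-dien-2-yl]-2-oxooxan-4-yl]propanal
Product: 21 (4aR,7S,8Z,11aR)-7-hydroxy-11-methylidene-4,4a,5,6,7,10,11,11a-octahydrocyclonona[c]pyran-3(1H)-one
Conditions: CrCl2 (10 equiv), NiCl2 (2 mol%), DMSO/THF, rt, slow addition to 0.003 M
Reagents that add atoms: none
Why: Zerovalent nickel, formed from NiCl2 by CrCl2, inserts into the C8–I bond with retention, hands the Z-alkenyl group to trivalent chromium, and the alkenylchromium species adds to the C7 aldehyde (intramolecular Nozaki–Hiyama–Kishi reaction, precedented for nine-membered carbocycles). The ring C4a–C5–C6–C7–C8–C9–C10–C11–C11a closes by carbonyl addition in a 9-exo-trig mode, helped by the gauche disposition of the two arms on the trans-diequatorial lactone. The new C7 carbinol centre is under substrate control by the ring-closing transition state; the 7S epimer drawn is expected to prevail, and the other is equally usable because step 14 erases this centre. The step needs retention of the Z geometry (already fixed in iodide 20 and held by the disubstituted alkenylchromium), attack on the aldehyde in preference to the lactone (secured by the low basicity and aldehyde preference of organochromium reagents), and cyclisation over oligomerisation (secured by slow addition at high dilution).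

Step 14
Reactants: 21 (4aR,7S,8Z,11aR)-7-hydroxy-11-methylidene-4,4a,5,6,7,10,11,11a-octahydrocyclonona[c]pyran-3(1H)-one
Product: 22 (4aR,8Z,11aR)-11-methylidene-4,4a,5,6,11,11a-hexahydrocyclonona[c]pyran-3,7(1H,10H)-dione
Conditions: Dess–Martin periodinane, NaHCO3, CH2Cl2, 0 °C
Reagents that add atoms: none
Why: buffered Dess–Martin oxidation gives the Z enone without base that could draw the C8–C9 or C11–C19 alkenes into conjugation, and it merges both C7 epimers.

Step 15
Reactants: 22 (4aR,8Z,11aR)-11-methylidene-4,4a,5,6,11,11a-hexahydrocyclonona[c]pyran-3,7(1H,10H)-dione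
Product: 23 (4aR,7S,8Z,11aR)-7-hydroxy-7-methyl-11-methylidene-4,4a,5,6,7,10,11,11a-octahydrocyclonona[c]pyran-3(1H)-one
Conditions: MeMgBr, CeCl3, THF, −78 °C
Reagents that add atoms: methylmagnesium bromide, C[Mg]Br
Why: the organocerium reagent adds 1,2 to the ketone far faster than to the lactone and is too weakly basic to enolise toward C10; attack is expected on the outer face of the folded cyclononenone, the face carrying the C4a–C4 bond, to give the 7S tertiary alcohol.

Step 16
Reactants: 23 (4aR,7S,8Z,11aR)-7-hydroxy-7-methyl-11-methylidene-4,4a,5,6,7,10,11,11a-octahydrocyclonona[c]pyran-3(1H)-one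
Product: 24 (4aR,7S,8R,9R,11aR)-8,9-epoxy-7-hydroxy-7-methyl-11-methylideneperhydrocyclonona[c]pyran-3-one
Conditions: VO(acac)2 (5 mol%), tBuOOH, CH2Cl2, 0 °C → rt
Reagents that add atoms: tert-butyl hydroperoxide, CC(C)(C)OO
Why: the vanadium alkoxide of the tertiary allylic alcohol delivers oxygen to the C8–C9 face syn to the hydroxyl (hydroxyl-directed epoxidation, cis-selective for medium-ring allylic alcohols), giving the 8R,9R epoxide and leaving the remote C11 methylene alone.

Step 17
Reactants: 25 2,3-O-isopropylidene-D-erythronolactone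
Product: 26 2-[(4R,5R)-5-(hydroxymethyl)-2,2-dimethyl-1,3-dioxolan-4-yl]propan-2-ol
Conditions: MeMgBr (3 equiv), THF, 0 °C → rt; aq. NH4Cl
Reagents that add atoms: methylmagnesium bromide, C[Mg]Br
Why: double Grignard addition to the lactone carbonyl builds the C15 dimethyl carbinol and frees the C12 hydroxyl, while the acetonide holds the C13 and C14 configurations of the sugar lactone.

Step 18
Reactants: 26 2-[(4R,5R)-5-(hydroxymethyl)-2,2-dimethyl-1,3-dioxolan-4-yl]propan-2-ol
Product: 27 (2R,3R)-4-methylpentane-1,2,3,4-tetrol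
Conditions: Dowex 50W (H+ form), MeOH/H2O, 50 °C
Reagents that add atoms: none
Why: acid-catalysed acetonide hydrolysis at this early stage lets every later protecting group of the side chain be removed by fluoride, so that no strong acid meets the epoxide.

Step 19
Reactants: 27 (2R,3R)-4-methylpentane-1,2,3,4-tetrol
Product: 28 (2R,3R)-4-methyl-1,2,3,4-tetrakis(triethylsilyloxy)pentane
Conditions: Et3SiOTf, 2,6-lutidine, CH2Cl2, −78 → 0 °C
Reagents that add atoms: triethylsilyl trifluoromethanesulfonate, CC[Si](CC)(CC)OS(=O)(=O)C(F)(F)F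
Why: the silyl triflate with a hindered base silylates all four hydroxyls, the tertiary one included.

Step 20
Reactants: 28 (2R,3R)-4-methyl-1,2,3,4-tetrakis(triethylsilyloxy)pentane
Product: 29 (2S,3R)-4-methyl-2,3,4-tris(triethylsilyloxy)pentanal
Conditions: (COCl)2, DMSO, CH2Cl2, −78 → −40 °C; Et3N, −78 → 0 °C
Reagents that add atoms: none
Why: under Swern conditions only the primary triethylsilyl ether is cleaved by the chlorosulfonium salt and oxidised in place to the aldehyde, the secondary and tertiary silyl ethers being too hindered (selective Swern oxidation of primary silyl ethers).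

Step 21
Reactants: 24 (4aR,7S,8R,9R,11aR)-8,9-epoxy-7-hydroxy-7-methyl-11-methylideneperhydrocyclonona[c]pyran-3-one; 29 (2S,3R)-4-methyl-2,3,4-tris(triethylsilyloxy)pentanal
Product: 30 epoxy lactone 24 carrying at C4 a (2R,3R)-1-hydroxy-4-methyl-2,3,4-tris(triethylsilyloxy)pentyl group (mixture at C4 and C12)
Conditions: LiN(iPr)2 (2.2 equiv), THF, −78 °C; then 29, −78 °C; aq. NH4Cl
Reagents that add atoms: none
Why: the lithium enolate of the δ-lactone (the second equivalent of base holds the tertiary hydroxyl as its alkoxide) adds to the aldehyde at −78 °C (aldol addition); the configurations at C4 and C12 do not matter because both carbons become sp2.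

Step 22
Reactants: 30 aldol adduct (C4-substituted epoxy δ-lactone, tris-silyl ether)
Product: 32 γ-lactone pentol (C3 lactonised onto the C13 oxygen; hydroxyls at C1, C12, C14, C15 and C7), via desilylated δ-lactone 31 (not isolated)
Conditions: Bu4NF, THF, 0 °C → rt
Reagents that add atoms: none
Why: fluoride removes the three silyl groups and the C13 alkoxide takes over the acyl group from the C1 oxygen, the five-membered lactone being favoured over the six-membered one (translactonisation).

Step 23
Reactants: 32 γ-lactone pentol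
Product: 34 butenolide diacetate (C4=C12 in the lactone ring; acetates on the C1 and C14 oxygens), via triacetate 33 (not isolated)
Conditions: Ac2O, pyridine, CH2Cl2, rt; then DBU (1.1 equiv), 0 °C
Reagents that add atoms: acetic anhydride, CC(=O)OC(C)=O
Why: acetylation of the primary and secondary hydroxyls makes the C12 oxygen a leaving group β to the lactone carbonyl, and one equivalent of DBU effects E1cB elimination to the butenolide, whose ring fixes C13 cis to C3 across C4=C12; the acetic acid released consumes the base before it can deprotonate C13.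

Step 24
Reactants: 34 butenolide diacetate
Product: 35 lactol tetrol (2-hydroxy-2,5-dihydrofuran; hydroxyls at C1, C14, C15 and C7; mixture at C3)
Conditions: iBu2AlH (8 equiv), CH2Cl2, −78 °C; MeOH, aq. KNaC4H4O6
Reagents that add atoms: none
Why: at −78 °C iBu2AlH reduces the butenolide carbonyl only to the lactol (1,2-reduction) and cleaves both acetates reductively, while the epoxide is inert at this temperature.

Step 25
Reactants: 35 lactol tetrol
Product: 36 target, (3S,4aS,7S,8R,9R,11aR,13R,14R)-configured furo-pyran acetal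
Conditions: PPTS (cat.), 4 Å molecular sieves, CH2Cl2, 0 °C → rt
Reagents that add atoms: none
Why: mild acid ionises the allylic lactol to an oxocarbenium ion that the C1 hydroxyl captures in a six-membered ring (intramolecular acetalisation); the acetal forms reversibly, so C3 should settle as 3S, which allows a chair pyran with the C4a and C11a ring bonds equatorial, and the low acidity spares the epoxide and disfavours aromatisation to a furan.

**Compound list**

1 | (S)-4-benzyloxazolidin-2-one | O=C1N[C@@H](Cc2ccccc2)CO1 | starting material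
2 | 3-methylbut-2-enoyl chloride | CC(C)=CC(Cl)=O | starting material
3 | (S)-4-benzyl-3-(3-methylbut-2-enoyl)oxazolidin-2-one | CC(C)=CC(=O)N1[C@@H](Cc2ccccc2)COC1=O | intermediate
4 | benzyl chloromethyl ether | ClCOCc1ccccc1 | starting material
5 | (S)-4-benzyl-3-[(2R)-2-[(benzyloxy)methyl]-3-methylbut-3-enoyl]oxazolidin-2-one | C=C(C)[C@H](COCc1ccccc1)C(=O)N1[C@@H](Cc2ccccc2)COC1=O | intermediate
6 | (2S)-2-[(benzyloxy)methyl]-3-methylbut-3-en-1-ol | C=C(C)[C@H](COCc1ccccc1)CO | intermediate
7 | (2R)-2-[(benzyloxy)methyl]-3-methylbut-3-enal | C=C(C)[C@H](COCc1ccccc1)C=O | intermediate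
8 | methyl 2-[bis(2,2,2-trifluoroethoxy)phosphoryl]acetate | COC(=O)CP(=O)(OCC(F)(F)F)OCC(F)(F)F | starting material
9 | methyl (2Z,4R)-4-[(benzyloxy)methyl]-5-methylhexa-2,5-dienoate | C=C(C)[C@H](COCc1ccccc1)/C=C\C(=O)OC | intermediate
10 | methyl (2Z,4R)-4-(hydroxymethyl)-5-methylhexa-2,5-dienoate | C=C(C)[C@H](CO)/C=C\C(=O)OC | intermediate (not isolated)
11 | (5R)-5-(prop-1-en-2-yl)-5,6-dihydro-2H-pyran-2-one | O=C1C=C[C@H](C(C)=C)CO1 | intermediate
12 | 2-(2-bromoethyl)-1,3-dioxolane | BrCCC1OCCO1 | starting material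
13 | [2-(1,3-dioxolan-2-yl)ethyl]magnesium bromide | Br[Mg]CCC1OCCO1 | intermediate (not isolated)
14 | (4R,5R)-4-[2-(1,3-dioxolan-2-yl)ethyl]-5-(prop-1-en-2-yl)oxan-2-one | O=C1C[C@@H](CCC2OCCO2)[C@H](C(C)=C)CO1 | intermediate
15 | (4R,5R)-5-(3-chloroprop-1-en-2-yl)-4-[2-(1,3-dioxolan-2-yl)ethyl]oxan-2-one | O=C1C[C@@H](CCC2OCCO2)[C@H](C(=C)CCl)CO1 | intermediate
16 | ethynyltrimethylsilane | C#C[Si](C)(C)C | starting material
17 | (4R,5R)-4-[2-(1,3-dioxolan-2-yl)ethyl]-5-[5-(trimethylsilyl)pent-1-en-4-yn-2-yl]oxan-2-one | O=C1C[C@@H](CCC2OCCO2)[C@H](C(=C)CC#C[Si](C)(C)C)CO1 | intermediate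
18 | (4R,5R)-4-[2-(1,3-dioxolan-2-yl)ethyl]-5-(5-iodopent-1-en-4-yn-2-yl)oxan-2-one | O=C1C[C@@H](CCC2OCCO2)[C@H](C(=C)CC#CI)CO1 | intermediate
19 | (4R,5R)-4-[2-(1,3-dioxolan-2-yl)ethyl]-5-[(4Z)-5-iodopenta-1,4-dien-2-yl]oxan-2-one | O=C1C[C@@H](CCC2OCCO2)[C@H](C(=C)C/C=C\I)CO1 | intermediate
20 | 3-[(4R,5R)-5-[(4Z)-5-iodopenta-1,4-dien-2-yl]-2-oxooxan-4-yl]propanal | O=C1C[C@@H](CCC=O)[C@H](C(=C)C/C=C\I)CO1 | intermediate
21 | (4aR,7S,8Z,11aR)-7-hydroxy-11-methylidene-4,4a,5,6,7,10,11,11a-octahydrocyclonona[c]pyran-3(1H)-one | O=C1C[C@H]2CC[C@H](O)/C=C\CC(=C)[C@@H]2CO1 | intermediate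
22 | (4aR,8Z,11aR)-11-methylidene-4,4a,5,6,11,11a-hexahydrocyclonona[c]pyran-3,7(1H,10H)-dione | O=C1C[C@H]2CCC(=O)/C=C\CC(=C)[C@@H]2CO1 | intermediate
23 | (4aR,7S,8Z,11aR)-7-hydroxy-7-methyl-11-methylidene-4,4a,5,6,7,10,11,11a-octahydrocyclonona[c]pyran-3(1H)-one | O=C1C[C@H]2CC[C@](C)(O)/C=C\CC(=C)[C@@H]2CO1 | intermediate
24 | (4aR,7S,8R,9R,11aR)-8,9-epoxy-7-hydroxy-7-methyl-11-methylideneperhydrocyclonona[c]pyran-3-one | O=C1C[C@H]2CC[C@](C)(O)[C@@H]3O[C@@H]3CC(=C)[C@@H]2CO1 | intermediate
25 | 2,3-O-isopropylidene-D-erythronolactone | O=C1OC[C@H]2OC(C)(C)O[C@@H]12 | starting material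
26 | 2-[(4R,5R)-5-(hydroxymethyl)-2,2-dimethyl-1,3-dioxolan-4-yl]propan-2-ol | OC[C@H]1OC(C)(C)O[C@H]1C(C)(C)O | intermediate
27 | (2R,3R)-4-methylpentane-1,2,3,4-tetrol | OC[C@@H](O)[C@@H](O)C(C)(C)O | intermediate
28 | (2R,3R)-4-methyl-1,2,3,4-tetrakis(triethylsilyloxy)pentane | CC[Si](CC)(CC)OC[C@@H](O[Si](CC)(CC)CC)[C@@H](O[Si](CC)(CC)CC)C(C)(C)O[Si](CC)(CC)CC | intermediate
29 | (2S,3R)-4-methyl-2,3,4-tris(triethylsilyloxy)pentanal | O=C[C@@H](O[Si](CC)(CC)CC)[C@@H](O[Si](CC)(CC)CC)C(C)(C)O[Si](CC)(CC)CC | intermediate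
30 | aldol adduct: lactone 24 with a (2R,3R)-1-hydroxy-4-methyl-2,3,4-tris(triethylsilyloxy)pentyl group at C4 (mixture at C4 and C12) | O=C1C(C(O)[C@@H](O[Si](CC)(CC)CC)[C@@H](O[Si](CC)(CC)CC)C(C)(C)O[Si](CC)(CC)CC)[C@H]2CC[C@](C)(O)[C@@H]3O[C@@H]3CC(=C)[C@@H]2CO1 | intermediate
31 | desilylated δ-lactone: lactone 24 with a (2R,3R)-1,2,3,4-tetrahydroxy-4-methylpentyl group at C4 | O=C1C(C(O)[C@@H](O)[C@@H](O)C(C)(C)O)[C@H]2CC[C@](C)(O)[C@@H]3O[C@@H]3CC(=C)[C@@H]2CO1 | intermediate (not isolated)
32 | γ-lactone pentol: 3-hydroxy-γ-butyrolactone (C3 carbonyl, ring oxygen on C13) bearing at C13 the (1R)-1,2-dihydroxy-2-methylpropyl chain and at C4 the epoxy-cyclononane (C11a hydroxymethyl, C7 carbinol, 8,9-epoxide, C11 methylene) | C=C1C[C@H]2O[C@H]2[C@@](C)(O)CC[C@@H]([C@H]1CO)C1C(O)[C@H]([C@@H](O)C(C)(C)O)OC1=O | intermediate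
33 | triacetate of 32 (acetates on the C1, C12 and C14 oxygens) | C=C1C[C@H]2O[C@H]2[C@@](C)(O)CC[C@@H]([C@H]1COC(C)=O)C1C(OC(C)=O)[C@H]([C@@H](OC(C)=O)C(C)(C)O)OC1=O | intermediate (not isolated)
34 | butenolide diacetate: (13R)-butenolide with C4=C12, acetates on the C1 and C14 oxygens | C=C1C[C@H]2O[C@H]2[C@@](C)(O)CC[C@@H]([C@H]1COC(C)=O)C1=C[C@H]([C@@H](OC(C)=O)C(C)(C)O)OC1=O | intermediate
35 | lactol tetrol: 2-hydroxy-2,5-dihydrofuran from 34, all acetates removed (mixture at C3) | C=C1C[C@H]2O[C@H]2[C@@](C)(O)CC[C@@H]([C@H]1CO)C1=C[C@H]([C@@H](O)C(C)(C)O)OC1O | intermediate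
36 | target CNP0281409.2, (3S,4aS,7S,8R,9R,11aR,13R,14R) | C=C1C[C@H]2O[C@H]2[C@@](C)(O)CC[C@@H]2C3=C[C@H]([C@@H](O)C(C)(C)O)O[C@@H]3OC[C@@H]12 | target

**Totals and risks**

Total step count: 25. Longest linear sequence: 21 steps (steps 1–16, then 21–25); steps 17–20 make the side-chain aldehyde 29.

Step 13 (oligomerisation or protodeiodination outrunning the slow nine-membered ring closure). The fallback sets out from allylic chloride 15 and returns at 21. Stille coupling of 15 with tributyl(vinyl)stannane (Pd2(dba)3, AsPh3, THF) would give the skipped triene acetal F1. 1 M HCl in THF would free the aldehyde F2. Vinylmagnesium bromide at −78 °C, which takes the aldehyde before the lactone, would give the allylic alcohol F3. Ring-closing metathesis with second-generation Grubbs catalyst in dilute CH2Cl2 would then join C8 and C9 with loss of ethene, the ring size enforcing the Z alkene, to give 21 as its C7 epimers. The 1,1-disubstituted C11 methylene should engage the ruthenium carbene more slowly than the two monosubstituted alkenes.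

Step 15 (methyl delivery to the wrong face of the cyclononenone carbonyl, or γ-enolisation toward C10). The fallback sets out from 21 (7S epimer; the 7R epimer would first be inverted by a Mitsunobu sequence) and returns at 24. Hydroxyl-directed epoxidation of the secondary allylic alcohol (VO(acac)2, tBuOOH) would give the cis-epoxy alcohol F4. Dess–Martin oxidation would give the epoxy ketone F5. MeMgBr, chelated between the ketone and epoxide oxygens, would add anti to C9 and so place the new hydroxyl syn to the epoxide, which is 24. The C7 configuration is then tied to the neighbouring epoxide instead of the remote ring-fusion centres.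

Step 23 (loss of the C13 configuration by deprotonation of the butenolide γ-position, or vinylogous expulsion of the C14 acetate, during the base-induced elimination). The fallback sets out from aldol adduct 30 and returns at 35. Dess–Martin oxidation of the C12 hydroxyl would give the β-keto lactone F6. Buffered HF·pyridine would remove the silyl groups, and the C13 hydroxyl would close onto C3 to give the tetronic acid F7. PhNTf2/Et3N would triflate only the acidic enol, giving the enol triflate F8. Pd(OAc)2/PPh3 with HCO2H/Bu3N would replace the triflate by hydrogen to give the butenolide tetrol F9, which iBu2AlH at −78 °C would reduce to lactol 35. No leaving group is placed on C14 and no E1cB step is needed.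

**Further compounds**

F1 | step 13 | (4R,5R)-4-[2-(1,3-dioxolan-2-yl)ethyl]-5-(penta-1,4-dien-2-yl)oxan-2-one | O=C1C[C@@H](CCC2OCCO2)[C@H](C(=C)CC=C)CO1
F2 | step 13 | 3-[(4R,5R)-2-oxo-5-(penta-1,4-dien-2-yl)oxan-4-yl]propanal | O=C1C[C@@H](CCC=O)[C@H](C(=C)CC=C)CO1
F3 | step 13 | (4R,5R)-4-(3-hydroxypent-4-en-1-yl)-5-(penta-1,4-dien-2-yl)oxan-2-one (carbinol epimers) | O=C1C[C@@H](CCC(O)C=C)[C@H](C(=C)CC=C)CO1
F4 | step 15 | cis-epoxy alcohol: 8,9-epoxide of 21 on the face of the C7 hydroxyl | O=C1C[C@H]2CC[C@H](O)[C@@H]3O[C@@H]3CC(=C)[C@@H]2CO1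
F5 | step 15 | (4aR,8R,9R,11aR)-8,9-epoxy-11-methylideneperhydrocyclonona[c]pyran-3,7-dione | O=C1C[C@H]2CCC(=O)[C@@H]3O[C@@H]3CC(=C)[C@@H]2CO1
F6 | step 23 | β-keto lactone: 30 with the C12 carbinol oxidised to the ketone | O=C1C(C(=O)[C@@H](O[Si](CC)(CC)CC)[C@@H](O[Si](CC)(CC)CC)C(C)(C)O[Si](CC)(CC)CC)[C@H]2CC[C@](C)(O)[C@@H]3O[C@@H]3CC(=C)[C@@H]2CO1
F7 | step 23 | tetronic acid: 4-hydroxybutenolide (enol at C12, ring oxygen on C13) with free C1, C14, C15 and C7 hydroxyls | C=C1C[C@H]2O[C@H]2[C@@](C)(O)CC[C@@H]([C@H]1CO)C1=C(O)[C@H]([C@@H](O)C(C)(C)O)OC1=O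
F8 | step 23 | enol triflate of F7 at the C12 oxygen | C=C1C[C@H]2O[C@H]2[C@@](C)(O)CC[C@@H]([C@H]1CO)C1=C(OS(=O)(=O)C(F)(F)F)[C@H]([C@@H](O)C(C)(C)O)OC1=O
F9 | step 23 | butenolide tetrol: 34 without its two acetyl groups | C=C1C[C@H]2O[C@H]2[C@@](C)(O)CC[C@@H]([C@H]1CO)C1=C[C@H]([C@@H](O)C(C)(C)O)OC1=O
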